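Assumption: the SMILES is taken as the absolute configuration, which is (1R,2R,3S,5S) on the cyclopentane (C1 = quaternary carbon, C2 = CH–CH2OAr, C3 = CHMe, C5 = CH–isobutenyl).

## Retrosynthetic overview
1. The acid comes from its methyl ester by esterase hydrolysis. The aryl ether C–O bond comes from a Mitsunobu reaction of umbelliferone with the cyclopentylmethanol.
2. The isobutenyl group (Wittig) and the propionate chain both come from oxidative cleavage of the C4=C5 enol silane of a cis-hydrindanone. The cis ring fusion fixes C5 relative to the quaternary C1.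
3. The hydrindenone comes from MVK annulation (Mukaiyama–Michael, then aldol) onto the enol silane formed by vinyl-cuprate addition to (S)-2,4-dimethylcyclopent-2-enone. Stereocontrol is relayed anti at each step: Me, then vinyl, then quaternary carbon.
4. The enone comes from (S)-4-silyloxycyclopentenone by cuprate addition/elimination (chirality relay) and iodination/Negishi methylation. The silyloxyenone comes from lipase desymmetrisation of a meso-diacetate.
5. Ring order: the cyclopentane is present from the start. A temporary six-membered ring is built in step 11 and cleaved in step 16. The coumarin is attached intact.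

(β = face of the quaternary methyl; α = opposite face.)

## Route

**Step 1**
Reactants: 1, cis-3,5-diacetoxycyclopent-1-ene (meso)
Product: 2, (1R,4S)-4-hydroxycyclopent-2-en-1-yl acetate
Conditions: lipase (immobilised Candida antarctica lipase B), MeOH, MTBE, 5 °C
Reagents that add atoms: none
Why: In this lipase-catalysed enantiotopos-selective transesterification (meso desymmetrisation) the enzyme removes only the acetate on the (S)-carbinol carbon, which defines both stereocentres in >99% ee with a 100% theoretical yield and a recrystallisable product.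

**Step 2**
Reactants: 2
Product: 3, (1R,4S)-4-(tert-butyldimethylsilyloxy)cyclopent-2-en-1-yl acetate
Conditions: TBSCl, imidazole, DMF, rt
Reagents that add atoms: TBSCl, CC(C)(C)[Si](C)(C)Cl
Why: Standard silylation of the free secondary alcohol occurs without touching either stereocentre.

**Step 3**
Reactants: 3
Product: 4, (1R,4S)-4-(tert-butyldimethylsilyloxy)cyclopent-2-en-1-ol
Conditions: K2CO3, MeOH, 0 °C
Reagents that add atoms: none
Why: Mild Zemplén-type methanolysis removes the acetate while the TBS ether survives.

**Step 4**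
Reactants: 4
Product: 5, (S)-4-(tert-butyldimethylsilyloxy)cyclopent-2-en-1-one
Conditions: Dess–Martin periodinane, NaHCO3, CH2Cl2, 0 °C → rt
Reagents that add atoms: none
Why: Neutral Dess–Martin oxidation of the allylic alcohol leaves the silyloxy-bearing stereocentre, originally the enzyme-liberated OH carbon, as the (S)-enone.

**Step 5**
Reactants: 5
Product: 6, (3S,4S)-4-(tert-butyldimethylsilyloxy)-3-methylcyclopentan-1-one (Me trans to OTBS)
Conditions: Me2CuLi (MeLi, CuI), Et2O, −78 °C; NH4Cl/NH3
Reagents that add atoms: lithium dimethylcuprate, [Li+].C[Cu-]C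
Why: Gilman conjugate addition to a 4-silyloxycyclopentenone occurs anti to the OTBS group (prostaglandin-type precedent) and sets the ring C–Me stereocentre of the target.

**Step 6**
Reactants: 6
Product: 7, (S)-4-methylcyclopent-2-en-1-one
Conditions: DBU, CH2Cl2, 0 °C, short contact; telescoped as a solution because the product is volatile
Reagents that add atoms: none
Why: E1cB β-elimination of silanolate gives the transposed enone, and the chirality now resides only in the non-acidified methyl-bearing carbon.

**Step 7**
Reactants: 7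
Product: 8, (S)-2-iodo-4-methylcyclopent-2-en-1-one
Conditions: I2, pyridine/CH2Cl2, 0 °C → rt
Reagents that add atoms: iodine, II
Why: Johnson α-iodination (pyridine addition, iodination, elimination) is specific for the enone α-carbon and does not involve C4.

**Step 8**
Reactants: 8
Product: 9, (S)-2,4-dimethylcyclopent-2-en-1-one
Conditions: Me2Zn, PdCl2(dppf) (3 mol %), THF, 0 °C → rt
Reagents that add atoms: dimethylzinc, C[Zn]C
Why: Base-free Negishi coupling of an α-iodoenone installs the future quaternary methyl without a racemising dienolate.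

**Step 9**
Reactants: 9
Product: 10, {[(3R,4S)-3-ethenyl-2,4-dimethylcyclopent-1-en-1-yl]oxy}trimethylsilane (vinyl trans to 4-Me)
Conditions: vinylMgBr, CuBr·SMe2, TMSCl, DMPU, THF, −78 °C; Et3N, cold NaHCO3
Reagents that add atoms: vinylmagnesium bromide, C=C[Mg]Br; TMSCl, C[Si](C)(C)Cl
Why: TMSCl-accelerated cuprate conjugate addition occurs anti to the C4 methyl, giving the trans-3,4 relationship, and traps the tetrasubstituted enolate regiospecifically as its enol silane.

**Step 10**
Reactants: 10; 11, methyl vinyl ketone
Product: 12, (2S,3R,4S)-3-ethenyl-2,4-dimethyl-2-(3-oxobutyl)cyclopentan-1-one (oxobutyl chain trans to vinyl, C2-Me cis to vinyl)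
Conditions: TiCl4, CH2Cl2, −78 °C; aq. NaHCO3
Reagents that add atoms: methyl vinyl ketone, C=CC(C)=O
Why: In this Mukaiyama–Michael addition the activated enone approaches the enol silane anti to the adjacent vinyl group, the vicinal-trans rule used in steroid CD-ring syntheses, and this sets the quaternary stereocentre.

**Step 11**
Reactants: 12
Product: 13, (1R,2S,7aS)-1-ethenyl-2,7a-dimethyl-1,2,3,6,7,7a-hexahydro-5H-inden-5-one
Conditions: KOH, MeOH, 60 °C
Reagents that add atoms: none
Why: This is the aldol cyclodehydration half of a Robinson annulation (methyl-ketone CH3 onto the ring C=O), and none of the three stereocentres is α to a carbonyl, so none can epimerise.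

**Step 12**
Reactants: 13
Product: 14, (1R,2S,7aS)-2,7a-dimethyl-5-oxo-2,3,5,6,7,7a-hexahydro-1H-indene-1-carbaldehyde
Conditions: OsO4 (2 mol %), NaIO4, 2,6-lutidine, dioxane/H2O, rt
Reagents that add atoms: OsO4, O=[Os](=O)(=O)=O; NaIO4, [Na+].[O-]I(=O)(=O)=O
Why: Lemieux–Johnson cleavage takes the electron-rich monosubstituted alkene in preference to the hindered, electron-poor enone C=C, and the β-CHO (trans to the 2-Me) is also the thermodynamic epimer.

**Step 13**
Reactants: 14
Product: 15, (1R,2S,7aS)-1-(hydroxymethyl)-2,7a-dimethyl-1,2,3,6,7,7a-hexahydro-5H-inden-5-one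
Conditions: NaBH4 (0.5 equiv), CH2Cl2/MeOH, −78 °C
Reagents that add atoms: none
Why: This is a chemoselective borohydride reduction, since at −78 °C the aldehyde reacts far faster than the conjugated ketone.

**Step 14**
Reactants: 15
Product: 16, (1R,2S,7aS)-1-[(tert-butyldimethylsilyloxy)methyl]-2,7a-dimethyl-1,2,3,6,7,7a-hexahydro-5H-inden-5-one
Conditions: TBSCl, imidazole, DMF, rt
Reagents that add atoms: TBSCl, CC(C)(C)[Si](C)(C)Cl
Why: Silyl protection keeps the primary alcohol out of the reduction, ozonolysis and ylide steps that follow.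

**Step 15**
Reactants: 16
Product: 17, (1R,2S,3aS,7aR)-1-[(tert-butyldimethylsilyloxy)methyl]-5-(dimethylphenylsilyloxy)-2,7a-dimethyl-2,3,3a,6,7,7a-hexahydro-1H-indene (cis-fused, 3a-H cis to 7a-Me, C4=C5 enol silane)
Conditions: [(Ph3P)CuH]6 (5 mol %), PhMe2SiH, toluene, rt; used crude
Reagents that add atoms: dimethylphenylsilane, C[SiH](C)c1ccccc1
Why: Stryker-type CuH 1,4-hydrosilylation delivers hydride to C3a on the angular-methyl face, giving the cis-hydrindane usually seen with Hajos–Parrish-type enones (the α-2-Me reinforces this), and fixes the enol silane regiospecifically at C4=C5.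

**Step 16**
Reactants: 17
Product: 18, 3-[(1S,2R,3S,5R)-2-[(tert-butyldimethylsilyloxy)methyl]-5-formyl-1,3-dimethylcyclopentyl]propanoic acid
Conditions: O3, CH2Cl2/MeOH, −78 °C; Me2S, −78 °C → rt
Reagents that add atoms: ozone, [O-][O+]=O
Why: Ozonolysis of the silyl enol ether cleaves only C4=C5 and gives the differentiated aldehyde (C4) and carboxylic acid (C5) directly, with the cis ring fusion carried over as the formyl/propionate cis relationship.

**Step 17**
Reactants: 18
Product: 19, methyl 3-[(1S,2R,3S,5R)-2-[(tert-butyldimethylsilyloxy)methyl]-5-formyl-1,3-dimethylcyclopentyl]propanoate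
Conditions: TMSCHN2, toluene/MeOH, 0 °C
Reagents that add atoms: trimethylsilyldiazomethane, C[Si](C)(C)C=[N+]=[N-]
Why: Base-free diazoalkane esterification masks the acid without epimerising the α-stereocentre of the aldehyde.

**Step 18**
Reactants: 19; 20, isopropyltriphenylphosphonium iodide
Product: 21, methyl 3-[(1R,2R,3S,5S)-2-[(tert-butyldimethylsilyloxy)methyl]-1,3-dimethyl-5-(2-methylprop-1-en-1-yl)cyclopentyl]propanoate
Conditions: 20, n-BuLi (0.95 equiv relative to 20), THF, 0 °C; then 19, −78 → 0 °C
Reagents that add atoms: isopropyltriphenylphosphonium iodide, CC(C)[P+](c1ccccc1)(c1ccccc1)c1ccccc1.[I-]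
Why: In this Wittig olefination the non-stabilised isopropylidene ylide adds to the aldehyde much faster than it enolises it or attacks the ester, so the stereocentre is retained and there is no E/Z issue.

**Step 19**
Reactants: 21
Product: 22, methyl 3-[(1R,2R,3S,5S)-2-(hydroxymethyl)-1,3-dimethyl-5-(2-methylprop-1-en-1-yl)cyclopentyl]propanoate
Conditions: TBAF, AcOH, THF, rt
Reagents that add atoms: none
Why: Buffered fluoride desilylation leaves the methyl ester and the trisubstituted alkene untouched.

**Step 20**
Reactants: 22; 23, umbelliferone (7-hydroxycoumarin)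
Product: 24, methyl ferulsinaate (methyl ester of the target, 7-O-alkylated coumarin)
Conditions: PPh3, DIAD, THF, 0 °C → rt
Reagents that add atoms: umbelliferone, Oc1ccc2ccc(=O)oc2c1
Why: Mitsunobu etherification of a primary alcohol with an acidic phenol (pKa ≈ 8) forms the C–O bond at the CH2, so no stereocentre is involved.

**Step 21**
Reactants: 24
Product: 25, ferulsinaic acid, 3-[(1R,2R,3S,5S)-1,3-dimethyl-5-(2-methylprop-1-en-1-yl)-2-{[(2-oxo-2H-chromen-7-yl)oxy]methyl}cyclopentyl]propanoic acid
Conditions: carboxylesterase (pig liver esterase), phosphate buffer pH 7.4/DMSO 9:1, 30 °C, pH-stat; acidify to pH 4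
Reagents that add atoms: water, O
Why: Esterase hydrolysis of the unhindered terminal methyl ester at neutral pH, as used for base-labile prostaglandin esters, frees the acid without opening the coumarin lactone.

## Compound list
| No. | Name | SMILES | Role |
|---|---|---|---|
| 1 | cis-3,5-diacetoxycyclopentene (meso) | CC(=O)O[C@H]1C=C[C@@H](OC(C)=O)C1 | starting material |
| 2 | (1R,4S)-4-hydroxycyclopent-2-enyl acetate | CC(=O)O[C@H]1C=C[C@@H](O)C1 | intermediate |
| 3 | (1R,4S)-4-TBSO-cyclopent-2-enyl acetate | CC(=O)O[C@H]1C=C[C@@H](O[Si](C)(C)C(C)(C)C)C1 | intermediate |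
| 4 | (1R,4S)-4-TBSO-cyclopent-2-enol | O[C@H]1C=C[C@@H](O[Si](C)(C)C(C)(C)C)C1 | intermediate |
| 5 | (S)-4-TBSO-cyclopent-2-enone | O=C1C=C[C@@H](O[Si](C)(C)C(C)(C)C)C1 | intermediate |
| 6 | (3S,4S)-3-methyl-4-TBSO-cyclopentanone | O=C1C[C@H](C)[C@@H](O[Si](C)(C)C(C)(C)C)C1 | intermediate |
| 7 | (S)-4-methylcyclopent-2-enone | O=C1C[C@H](C)C=C1 | intermediate |
| 8 | (S)-2-iodo-4-methylcyclopent-2-enone | O=C1C[C@H](C)C=C1I | intermediate |
| 9 | (S)-2,4-dimethylcyclopent-2-enone | O=C1C[C@H](C)C=C1C | intermediate |
| 10 | (3R,4S) TMS enol ether | CC1=C(O[Si](C)(C)C)C[C@H](C)[C@H]1C=C | intermediate |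
| 11 | methyl vinyl ketone | C=CC(C)=O | starting material |
| 12 | (2S,3R,4S)-diketone | O=C1C[C@H](C)[C@@H](C=C)[C@]1(C)CCC(C)=O | intermediate |
| 13 | vinyl hydrindenone | O=C1C=C2C[C@H](C)[C@@H](C=C)[C@]2(C)CC1 | intermediate |
| 14 | hydrindenone carbaldehyde | O=C1C=C2C[C@H](C)[C@@H](C=O)[C@]2(C)CC1 | intermediate |
| 15 | hydroxymethyl hydrindenone | O=C1C=C2C[C@H](C)[C@@H](CO)[C@]2(C)CC1 | intermediate |
| 16 | TBS ether of 15 | O=C1C=C2C[C@H](C)[C@@H](CO[Si](C)(C)C(C)(C)C)[C@]2(C)CC1 | intermediate |
| 17 | cis-hydrindene enol silane | C[Si](C)(c1ccccc1)OC1=C[C@@H]2C[C@H](C)[C@@H](CO[Si](C)(C)C(C)(C)C)[C@]2(C)CC1 | intermediate |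
| 18 | aldehyde acid | O=C[C@@H]1C[C@H](C)[C@@H](CO[Si](C)(C)C(C)(C)C)[C@]1(C)CCC(=O)O | intermediate |
| 19 | aldehyde methyl ester | O=C[C@@H]1C[C@H](C)[C@@H](CO[Si](C)(C)C(C)(C)C)[C@]1(C)CCC(=O)OC | intermediate |
| 20 | isopropyltriphenylphosphonium iodide | CC(C)[P+](c1ccccc1)(c1ccccc1)c1ccccc1.[I-] | starting material |
| 21 | isobutenyl TBS ether ester | CC(C)=C[C@@H]1C[C@H](C)[C@@H](CO[Si](C)(C)C(C)(C)C)[C@]1(C)CCC(=O)OC | intermediate |
| 22 | isobutenyl alcohol ester | CC(C)=C[C@@H]1C[C@H](C)[C@@H](CO)[C@]1(C)CCC(=O)OC | intermediate |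
| 23 | umbelliferone | Oc1ccc2ccc(=O)oc2c1 | starting material |
| 24 | methyl ferulsinaate | CC(C)=C[C@@H]1C[C@H](C)[C@@H](COc2ccc3ccc(=O)oc3c2)[C@]1(C)CCC(=O)OC | intermediate |
| 25 | ferulsinaic acid | CC(C)=C[C@@H]1C[C@H](C)[C@@H](COc2ccc3ccc(=O)oc3c2)[C@]1(C)CCC(=O)O | target |

## Summary
Total steps: 21. Longest linear sequence: 21 (fully linear; 11, 20 and 23 are purchased).

Steps most likely to fail:
1. **Step 10 (Mukaiyama–Michael, quaternary centre).** The risks are MVK polymerisation, protodesilylation of 10, and erosion of the diastereomer ratio by the 1,3-related α-methyl. Fallback: switch to the anionic Stork–Ganem annulation. Cleave 10 with MeLi to the lithium enolate, add it to 3-(triethylsilyl)but-3-en-2-one, then treat with NaOMe/MeOH, which desilylates and cyclises directly to 13.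
2. **Step 15 (CuH 1,4-hydrosilylation).** The enone is hindered and β,β-disubstituted, so reaction may be slow, and the cis/trans ratio has not been tested with these substituents. Fallback: separate the two tasks. Use heterogeneous hydrogenation (H2, Pd/C) to reach the cis-hydrindan-5-one. Then form the enol silane toward the ring fusion under thermodynamic control (TMSI, (TMS)2NH; 5β-3-ketosteroid analogy). Remove any Δ5 isomer and carry out the same ozonolysis.
3. **Step 18 (Wittig on a hindered, epimerisable aldehyde).** The risks are enolisation or epimerisation at C5 and low conversion with the bulky ylide. Fallback: use a non-basic two-step olefination. Ramirez gem-dibromo-olefination (CBr4, PPh3, Zn) is followed by double Pd-catalysed Negishi methylation (Me2Zn, Pd(P-t-Bu3)2) to give 21.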